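Everything rests on cutting the 1,2-dioxolane (O1–O2–C3–C4–C5) at C3–C4 and C5–O. C1–C3 with the C3 methyl is methyl acetoacetate held at the peroxyketal level; C4, C5 and the C5 methyl are the isopropenyl end of a triene that already carries C7 (R) and both E alkenes. One operation, a (3+2) annulation of a peroxycarbenium ion paired with a chiral disulfonimide anion, joins the halves, closes the ring and sets both fully substituted stereocentres C3 and C5. Its precursors are racemic methyl 3-methoxy-3-(triethylsilylperoxy)butanoate and (4R,7E,11E)-2,4-dimethyl-12-phenyldodeca-1,7,11-triene, the latter built by two cyclopropylcarbinyl openings, an asymmetric conjugate addition and a methylenation; a cold saponification ends the route.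

Key step: step 9

**Remarks**

- Numbering: C1 is the carboxyl carbon and C15 the phenyl-bearing carbon. The target is (3R,5R,7R), with the two ring methyl groups cis.
- Assumption: the sense of induction of the chiral catalyst in step 4 is taken as drawn, while in step 9 the catalyst enantiomer is chosen to deliver 17; both antipodes of each are available, and the configuration should be verified at ketone 9 (by correlation) and at dioxolane 17 (by identifying the diastereomer) before material is committed.
- Compounds 1, 5, 13 and 14 are racemic by design; each of these stereocentres is erased later (steps 1, 3 and 9).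
- Design of the key-step partners: the peroxide carries Et3Si, which is the group the catalyst recycles, so no external silicon source is consumed. The disulfonimide is silylated before the substrates are added, because the mixture contains no silyl nucleophile that would do this in the flask. The triene is the limiting partner. The ester stays methyl so that the last step is a cold hydrolysis.
- Safety: ethereal H2O2 and the low-molecular-weight peroxides 13 and 14 are handled in solution, behind a shield, and are not concentrated to dryness on scale.

**Route**

Step 1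
Reactants: 1 cyclopropyl(phenyl)methanol (racemic)
Product: 2 [(1E)-4-bromobut-1-en-1-yl]benzene
Conditions: 48% aq. HBr, 0 °C
Reagents that add atoms: hydrogen bromide, Br
Why: Acid-promoted cyclopropylcarbinyl-to-homoallyl bromide rearrangement (Julia olefin synthesis), in which bromide opens the benzylic cyclopropylcarbinyl cation at a ring CH2 and conjugation with the phenyl ring should make the new C14=C15 bond E.

Step 2
Reactants: 2 [(1E)-4-bromobut-1-en-1-yl]benzene; 3 cyclopropanecarbaldehyde
Product: 5 (4E)-1-cyclopropyl-5-phenylpent-4-en-1-ol (racemic), via Grignard reagent 4 (not isolated)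
Conditions: Mg, THF, 25 °C; then 3, 0 °C; aq. NH4Cl
Reagents that add atoms: none
Why: Grignard addition of a primary homoallylic organomagnesium (used at once and cold) to an unhindered aldehyde; the carbinol centre needs no control because it becomes an sp2 carbon in step 3.

Step 3
Reactants: 5 (4E)-1-cyclopropyl-5-phenylpent-4-en-1-ol
Product: 6 [(1E,5E)-8-bromoocta-1,5-dien-1-yl]benzene
Conditions: Me3SiBr, ZnBr2 (cat.), CH2Cl2, −20 °C
Reagents that add atoms: bromotrimethylsilane, C[Si](C)(C)Br
Why: Second cyclopropylcarbinyl-to-homoallyl bromide rearrangement, here under silyl bromide/ZnBr2 activation at low temperature; bromide opens the bisected secondary cation in the conformer that keeps the chain away from the breaking ring bond, which should give the E C10=C11 bond, and any Z isomer is removed on AgNO3-impregnated silica.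

Step 4
Reactants: 6 [(1E,5E)-8-bromoocta-1,5-dien-1-yl]benzene; 7 (3E)-pent-3-en-2-one
Product: 9 (4R,7E,11E)-4-methyl-12-phenyldodeca-7,11-dien-2-one, via Grignard reagent 8 (not isolated)
Conditions: Mg, Et2O, 25 °C; then slow combination with 7, CuBr·SMe2 (5 mol%), (S)-1-[(Rp)-2-(diphenylphosphino)ferrocenyl]ethyldicyclohexylphosphine (6 mol%), t-BuOMe, −75 °C; aq. NH4Cl
Reagents that add atoms: none
Why: Copper-catalysed asymmetric conjugate addition of a Grignard reagent to an acyclic enone, in which the CuBr complex of the ferrocenyl diphosphine delivers the alkyl group to the Si face of C4 of 7 and so sets C7 of the target as R (catalyst control), while slow mixing at low temperature suppresses 1,2-addition.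

Step 5
Reactants: 9 (4R,7E,11E)-4-methyl-12-phenyldodeca-7,11-dien-2-one
Product: 10 (4R,7E,11E)-2,4-dimethyl-12-phenyldodeca-1,7,11-triene
Conditions: Ph3PCH3Br, KOt-Bu, THF, 0 → 25 °C
Reagents that add atoms: methyltriphenylphosphonium bromide, C[P+](c1ccccc1)(c1ccccc1)c1ccccc1.[Br-]
Why: Wittig methylenation of a methyl ketone with the non-stabilised ylide; the stereocentre is β to the carbonyl and is not touched by enolisation.

Step 6
Reactants: 11 methyl acetoacetate
Product: 12 methyl 3,3-dimethoxybutanoate
Conditions: HC(OMe)3, MeOH, p-toluenesulfonic acid (cat.), 25 °C; NaOMe quench; distillation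
Reagents that add atoms: trimethyl orthoformate, COC(OC)OC; methanol, CO
Why: Acid-catalysed ketalisation driven by the orthoester as water scavenger; neutralisation before concentration prevents loss of methanol to the conjugated enol ether.

Step 7
Reactants: 12 methyl 3,3-dimethoxybutanoate
Product: 13 methyl 3-hydroperoxy-3-methoxybutanoate (racemic)
Conditions: anhydrous H2O2 in Et2O (3 equiv), (±)-camphor-10-sulfonic acid (cat.), 0 °C; NaHCO3
Reagents that add atoms: hydrogen peroxide, OO
Why: Acid-catalysed perhydrolysis of a ketal (exchange of one methoxy group through the methoxycarbenium ion); the second exchange should be slower because the hydroperoxy-substituted cation is less stabilised, so the reaction should stop at the hydroperoxy ketal.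

Step 8
Reactants: 13 methyl 3-hydroperoxy-3-methoxybutanoate
Product: 14 methyl 3-methoxy-3-[(triethylsilyl)peroxy]butanoate (racemic)
Conditions: Et3SiCl, imidazole, DMF, 0 °C
Reagents that add atoms: chlorotriethylsilane, CC[Si](Cl)(CC)CC
Why: O-Silylation of a hydroperoxide under mildly basic conditions; the peroxy carbon bears no hydrogen, so base-induced fragmentation of the peroxide is not possible, and the ketal and the ester are inert.

Step 9
Reactants: 10 (4R,7E,11E)-2,4-dimethyl-12-phenyldodeca-1,7,11-triene; 14 methyl 3-methoxy-3-[(triethylsilyl)peroxy]butanoate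
Product: 17 methyl 2-{(3R,5R)-3,5-dimethyl-5-[(2R,5E,9E)-2-methyl-10-phenyldeca-5,9-dien-1-yl]-1,2-dioxolan-3-yl}acetate, via peroxycarbenium ion 15 (not isolated), via tertiary carbocation 16 (not isolated)
Conditions: 3,3'-bis[3,5-bis(trifluoromethyl)phenyl]-1,1'-binaphthyl-2,2'-disulfonimide (10 mol%, enantiomer as required for 17), Me2C=C(OMe)OSiMe3 (10 mol%, 25 °C, pre-silylation), PhMe; then 10 (1.0 equiv), slow addition of 14 (1.5 equiv), −78 °C; Et3N quench at −78 °C
Reagents that add atoms: none
Why: Proposed new method: the N-silylated disulfonimide should abstract methoxide from racemic 14 (its stereocentre is erased) to give peroxycarbenium ion 15 as a contact ion pair with the chiral anion plus Et3SiOMe; the unsubstituted CH2 terminus of the 2-methylalk-1-ene of 10 then adds to C3 (bond C3–C4) to give tertiary cation 16, and the silylated distal peroxy oxygen collapses onto C5 (bond C5–O) and hands Et3Si+ back to the anion, which regenerates the Lewis acid. The closest known chemistry is the SnCl4- or TiCl4-mediated annulation of triethylsilylperoxy ketals with alkenes to 1,2-dioxolanes and the silylium–disulfonimide ion-pair catalysis of Mukaiyama-type additions; new is the relay of face selectivity from a chiral counter-anion to a peroxycarbenium ion. The 1,2-dioxolane is closed when the peroxy oxygen captures the trigonal cationic ring atom C5 through a five-membered envelope, a closure that would count as 5-endo-trig if C5 were an alkene carbon; here no π bond is broken, so the collapse is a plain cation–lone-pair combination without that stereoelectronic penalty. C3 is set in the C–C bond formation by the anion, which must shield one face of 15 (catalyst control, to be read directly from the diastereomer ratio because C7 is already homochiral), and C5 is set in the closure, where the envelope that places the C2 arm on C3 and the C6 chain on C5 pseudo-equatorial on one face and the two methyl groups on the other should give the cis-dimethyl (3R,5R) ring; C7 is too remote to bias either event. The step needs chemoselectivity for the isopropenyl group over the C10=C11 and styrenyl C14=C15 bonds: a fully substituted, ketone-derived electrophile adds readily only to an unsubstituted alkene terminus that leads to a tertiary cation, five-membered O-capture should be faster than six-membered cation–olefin cyclisation onto C10=C11, and low temperature with only a small excess of 14 and a cold amine quench protect the styrene and the product peroxide.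

Step 10
Reactants: 17 methyl 2-{(3R,5R)-3,5-dimethyl-5-[(2R,5E,9E)-2-methyl-10-phenyldeca-5,9-dien-1-yl]-1,2-dioxolan-3-yl}acetate
Product: 18 2-{(3R,5R)-3,5-dimethyl-5-[(2R,5E,9E)-2-methyl-10-phenyldeca-5,9-dien-1-yl]-1,2-dioxolan-3-yl}acetic acid
Conditions: LiOH, THF/H2O, 0 °C; then 1 M HCl to pH 3, 0 °C
Reagents that add atoms: lithium hydroxide, [Li+].[OH-]
Why: Saponification of a methyl ester by acyl–oxygen cleavage; C3 and C5 carry no hydrogen, so the base-induced fragmentation typical of peroxides with an α-hydrogen cannot occur, ester hydrolysis should outrun α-deprotonation and β-elimination of the peroxide, and no stereocentre or alkene is affected.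

**Compound list**

1 | cyclopropyl(phenyl)methanol (racemic) | OC(c1ccccc1)C1CC1 | starting material
2 | [(1E)-4-bromobut-1-en-1-yl]benzene | BrCC/C=C/c1ccccc1 | intermediate
3 | cyclopropanecarbaldehyde | O=CC1CC1 | starting material
4 | bromo[(3E)-4-phenylbut-3-en-1-yl]magnesium (Grignard reagent, formed in the flask) | Br[Mg]CC/C=C/c1ccccc1 | intermediate
5 | (4E)-1-cyclopropyl-5-phenylpent-4-en-1-ol (racemic) | OC(CC/C=C/c1ccccc1)C1CC1 | intermediate
6 | [(1E,5E)-8-bromoocta-1,5-dien-1-yl]benzene | BrCC/C=C/CC/C=C/c1ccccc1 | intermediate
7 | (3E)-pent-3-en-2-one | C/C=C/C(C)=O | starting material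
8 | bromo[(3E,7E)-8-phenylocta-3,7-dien-1-yl]magnesium (Grignard reagent, formed in the flask) | Br[Mg]CC/C=C/CC/C=C/c1ccccc1 | intermediate
9 | (4R,7E,11E)-4-methyl-12-phenyldodeca-7,11-dien-2-one | C[C@H](CC/C=C/CC/C=C/c1ccccc1)CC(C)=O | intermediate
10 | (4R,7E,11E)-2,4-dimethyl-12-phenyldodeca-1,7,11-triene | C[C@H](CC/C=C/CC/C=C/c1ccccc1)CC(C)=C | intermediate
11 | methyl acetoacetate (methyl 3-oxobutanoate) | CC(=O)CC(=O)OC | starting material
12 | methyl 3,3-dimethoxybutanoate | COC(=O)CC(C)(OC)OC | intermediate
13 | methyl 3-hydroperoxy-3-methoxybutanoate (racemic) | COC(=O)CC(C)(OC)OO | intermediate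
14 | methyl 3-methoxy-3-[(triethylsilyl)peroxy]butanoate (racemic) | COC(=O)CC(C)(OC)OO[Si](CC)(CC)CC | intermediate
15 | peroxycarbenium ion of 14 after loss of methoxide, (4-methoxy-4-oxobutan-2-ylidene)[(triethylsilyl)oxy]oxonium, paired with the disulfonimide anion (cation drawn) | COC(=O)CC(C)=[O+]O[Si](CC)(CC)CC | intermediate
16 | C5 carbocation of methyl (3R,7R,10E,14E)-3,5,7-trimethyl-15-phenyl-3-[(triethylsilyl)peroxy]pentadeca-10,14-dienoate, paired with the disulfonimide anion (cation drawn) | C[C@H](CC/C=C/CC/C=C/c1ccccc1)C[C+](C)C[C@](C)(CC(=O)OC)OO[Si](CC)(CC)CC | intermediate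
17 | methyl 2-{(3R,5R)-3,5-dimethyl-5-[(2R,5E,9E)-2-methyl-10-phenyldeca-5,9-dien-1-yl]-1,2-dioxolan-3-yl}acetate | C[C@H](CC/C=C/CC/C=C/c1ccccc1)C[C@]1(C)C[C@](C)(CC(=O)OC)OO1 | intermediate
18 | 2-{(3R,5R)-3,5-dimethyl-5-[(2R,5E,9E)-2-methyl-10-phenyldeca-5,9-dien-1-yl]-1,2-dioxolan-3-yl}acetic acid | C[C@H](CC/C=C/CC/C=C/c1ccccc1)C[C@]1(C)C[C@](C)(CC(=O)O)OO1 | target

**Step count and risks**

Total step count: 10. Longest linear sequence: 7 steps (steps 1, 2, 3, 4, 5, 9, 10); steps 6–8 form the second branch.

Steps most likely to fail:

1. Step 9 (proposed new method). The anion may discriminate the two faces of the peroxycarbenium ion poorly, since methyl and CH2CO2Me differ little in size and two geometries of the C=O+–O unit are possible. The cis/trans bias in the closure may be weak, proton loss from 15 or 16 may compete with annulation, and the silyl Lewis acid may attack the styrene. The fallback gives up catalyst control and relies on separation. It sets out from 10 and 14 and comes back at 17. The two are combined with stoichiometric SnCl4 in CH2Cl2 at −78 °C, the established achiral annulation of triethylsilylperoxy ketals with 1,1-disubstituted alkenes. Because C7 is homochiral, all four ring stereoisomers are diastereomers of one another, so 17 should be separable by preparative HPLC without resolution and can be identified by the cis relationship of its ring methyl groups. No new compound is made.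

2. Step 4. Face selectivity of the CuBr·SMe2/ferrocenyl diphosphine catalyst on the small β-methyl enone may be incomplete, and 1,2-addition of the Grignard reagent may compete; the C7 purity of the oily ketone cannot easily be upgraded later. The fallback replaces catalyst control by auxiliary control. It sets out from bromide 6 (as Grignard reagent 8) and comes back at ketone 9. Commercial (4R)-4-phenyl-1,3-oxazolidin-2-one is N-acylated (n-BuLi, THF, −78 °C, then (E)-but-2-enoyl chloride) to (4R)-3-[(2E)-but-2-enoyl]-4-phenyl-1,3-oxazolidin-2-one F1. Grignard reagent 8 with CuBr·SMe2 (THF/Me2S, −40 °C) should add to the β-carbon of the chelated s-cis imide on the face opposite the phenyl group, giving (4R)-3-[(3R,6E,10E)-3-methyl-11-phenylundeca-6,10-dienoyl]-4-phenyl-1,3-oxazolidin-2-one F2, which can be purified to a single diastereomer by chromatography or crystallisation. Me(MeO)NH·HCl/AlMe3 (CH2Cl2, 0 °C) cleaves the auxiliary to (3R,6E,10E)-N-methoxy-N,3-dimethyl-11-phenylundeca-6,10-dienamide F3, and MeMgBr (THF, 0 °C) gives 9.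

3. Step 3. E selectivity in the ring opening may be incomplete (a Z isomer would travel to the end), and the acidic medium may damage the styrene. The fallback fixes the geometry by syn-hydrometalation and a stereoretentive coupling. It sets out from bromide 2 (as Grignard reagent 4) and comes back at 6. Commercial tert-butyl(but-3-yn-1-yloxy)dimethylsilane is hydrozirconated with Cp2Zr(H)Cl and iodinated with I2 to tert-butyl{[(3E)-4-iodobut-3-en-1-yl]oxy}dimethylsilane F4. Grignard reagent 4 is transmetalated with ZnBr2 to bromo[(3E)-4-phenylbut-3-en-1-yl]zinc F5, and Negishi coupling with F4 under Pd(PPh3)4 catalysis (THF, 25 °C) gives tert-butyldimethyl{[(3E,7E)-8-phenylocta-3,7-dien-1-yl]oxy}silane F6. Bu4NF (THF) releases (3E,7E)-8-phenylocta-3,7-dien-1-ol F7, and CBr4/PPh3 (CH2Cl2, 0 °C) gives 6.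

Further compounds
F0 | step 9 | none | none
F1 | step 4 | (4R)-3-[(2E)-but-2-enoyl]-4-phenyl-1,3-oxazolidin-2-one | C/C=C/C(=O)N1[C@H](c2ccccc2)COC1=O
F2 | step 4 | (4R)-3-[(3R,6E,10E)-3-methyl-11-phenylundeca-6,10-dienoyl]-4-phenyl-1,3-oxazolidin-2-one | C[C@H](CC/C=C/CC/C=C/c1ccccc1)CC(=O)N1[C@H](c2ccccc2)COC1=O
F3 | step 4 | (3R,6E,10E)-N-methoxy-N,3-dimethyl-11-phenylundeca-6,10-dienamide | C[C@H](CC/C=C/CC/C=C/c1ccccc1)CC(=O)N(C)OC
F4 | step 3 | tert-butyl{[(3E)-4-iodobut-3-en-1-yl]oxy}dimethylsilane | I/C=C/CCO[Si](C)(C)C(C)(C)C
F5 | step 3 | bromo[(3E)-4-phenylbut-3-en-1-yl]zinc | Br[Zn]CC/C=C/c1ccccc1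
F6 | step 3 | tert-butyldimethyl{[(3E,7E)-8-phenylocta-3,7-dien-1-yl]oxy}silane | CC(C)(C)[Si](C)(C)OCC/C=C/CC/C=C/c1ccccc1
F7 | step 3 | (3E,7E)-8-phenylocta-3,7-dien-1-ol | OCC/C=C/CC/C=C/c1ccccc1
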